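Percent of the G charged, one E counted as two, was the unit agreed when the meeting opened on the north, east and south-east flasks.

all flasks: G 27 mM
- ash: D 2.7 mM; run made earlier
- larch: D 11 mM; run made earlier
- north: D 5.40 mM; time 5.0 min
- east: D 5.40 mM; time 6.0 min
- south-east: D 5.40 mM; time 3.0 min

| run | time / min | G / % | E / % | J / % | X / % |
|---|---|---|---|---|---|
| ash | 0.250 | 46.4 | 31.3 | 7.7 | 0 |
| ash | 0.667 | 26.0 | 44.0 | 13.2 | 0 |
| ash | 1.50 | 14.3 | 52.7 | 18.9 | 2.2 |
| ash | 4.00 | 4.3 | 55.9 | 22.5 | 6.8 |
| larch | 0.417 | 28.3 | 31.3 | 8.8 | 0.2 |
| larch | 1.33 | 10.8 | 39.6 | 14.0 | 2.8 |
| larch | 2.50 | 4.4 | 40.3 | 16.2 | 3.7 |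
| larch | 4.00 | 1.2 | 41.2 | 16.8 | 5.7 |

(readings scatter by 0.5 percentage points)

- which of these there is most of at the end, counted by the G in it, north (E / J / G / X)
- which of these there is most of at the end, counted by the G in it, east (E / J / G / X)
- which of these there is most of at the end, counted by the G in it, south-east (E / J / G / X)
- amount of the one of these that there is most of at the end, in percent of the G charged, north
- amount of the one of these that there is most of at the end, in percent of the G charged, east
- amount of the one of these that there is most of at the end, in percent of the G charged, south-east

- in percentages every species weighs as the G in it: one E counts as two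
- steps thought possible: J <-> X; G <-> L; 2 G -> E; G -> J; G + D -> Z
- a reading of G is of its free form alone

The bench chemist read the last row of the ash run: E was 65.6% of E, J and X together. The larch run gave 64.7%, close although its [D] was higher. The bench chemist therefore held the ash share good for north, whose [G] is the same.

The chair reckoned two routes, G leaving singly for J and in pairs for E. Pairs go as [G] squared and singles as [G], so their starting ratio goes with the [G] charged. With Z left aside and G used up, the share of E then comes to one minus the natural logarithm of (one plus the ratio), over the ratio. The ratio stands on both sides of that rule, so the chair went round. The first row of the ash run gave E over J at a mean G of 73.2%, a first answer of 5.55. Put back, that gave 5.47, and once more 5.43. The meeting kept this reading as the split, the starting rate of G to E over that of G to J at the [G] charged in the ash run, a selectivity factor.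

For north the chair took Z as the whole 20.0% that D can bind and took G as used up, which gave E at 52.6%. That is the chair's own figure, above the forecast.

The forecast named E, E and E for north, east and south-east, at 51% (49.3% to 52.8%), 51.3% (49.6% to 53.1%) and 50% (48.2% to 51.8%), on the ground that “E is clearly the largest product in both runs”.

    J ⇌ X (K = 0.690, k = 0.00194 s⁻¹)
    G ⇌ L (K = 0.290, k = 0.0169 s⁻¹)
    2 G → E (k = 0.818 M⁻¹ s⁻¹)
    G → J (k = 0.00715 s⁻¹)
    G + D → Z (k = 2.41 M⁻¹ s⁻¹)

The flasks give E first: north 51.3%, east 51.4%, south-east 50.6%, each below the top of the forecast's range and above its foot. In north at 5.00 min E holds 65.3% of E, J and X together, and the split gives 65.7% for G used up. With 110 mM of G in the north recipe, the split scales to 22.1 and the share to 85.8%. With D at 0.0491 equiv of G, and Z again taken as the whole that D can bind, the reckoning puts E at 81.6%. That neighbour gives E at 80.4%, a share of 85.6%.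

The runs are simulated for substances that don't exist.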